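**Early readings.** At early times the two runs had already parted, grey holding 40.6% of target at 1.00 h and ochre 16.8%. So before charging 2.0 M of substrate, the limiting reagent, on 3.00 M of coupling partner, I wanted to know whether this charge would keep enough target over 12 h or whether a leaner substrate charge should go in.

| flask | substrate | coupling partner | remark | time |
|---|---|---|---|---|
| grey | 1.3 M | 3 M | run made earlier |  |
| ochre | 2 M | 1.5 M | run made earlier |  |
| flask | 2.0 M | 3.00 M |  | 12 h |

| run | time / h | isomer of the product A / % | target / % |
|---|---|---|---|
| grey | 1.00 | 0.7 | 40.6 |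
| grey | 2.00 | 1.8 | 34.1 |
| grey | 2.50 | 2.6 | 32.2 |
| grey | 4.00 | 2.2 | 26.8 |
| grey | 6.00 | 1.8 | 20.5 |
| grey | 10.0 | 2.6 | 15.0 |
| grey | 15.0 | 1.6 | 10.3 |
| ochre | 1.00 | 0.5 | 16.8 |
| ochre | 2.00 | 0.8 | 11.9 |
| ochre | 4.00 | 2.0 | 7.3 |
| ochre | 8.00 | 0.8 | 3.4 |
| ochre | 15.0 | 0.2 | 2.3 |

(each reading ± 0.5 percentage points)

- a reading or a percentage of target counts all its forms, free or not

* share of isomer of the product A in isomer of the product A plus target at 12 s
* share of isomer of the product A in isomer of the product A plus target at 12 h
* which of isomer of the product A and target there is more of at 12 h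

**My reckoning.** The reciprocal of the target fraction rose roughly straight in both runs, within their scatter, like an apparent second-order decay. Between the first reading and 10.0 h in grey its slope was 0.467 h⁻¹, and up to 8.00 h in ochre it was 3.35 h⁻¹. I multiplied each slope by the spare partner, meaning partner charged per substrate charged less 0.5, a deduction I chose to bring the runs together, and this gave 0.844 h⁻¹ and 0.838 h⁻¹. Their mean, 0.841 h⁻¹, I carried as the wear constant, the slope of the reciprocal target fraction times the spare partner. The flask has 1.00 of spare partner and grey's partner charge, so I started it from grey's line at zero time, 50.1%, and reckoned 8.27% of target at 12 h. That stood above the highest grey reading of isomer of the product A, so I decided to charge the flask as planned and to watch the reciprocal of target. My reckoning gave no share.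

**The forecast.** It gave 0.1% at 12 s, 13% at 12 h and target ahead, reasoning: “This looks like isomer formed from target, not alongside it”.

**The result.** The flask gave shares of 1.17% at 12 s and 15.1% at 12 h, with 8.00% of target, against my 8.27%, and 1.42% of isomer of the product A, so target led, as forecast, while side product held 86.4% of the substrate charged.

    substrate + coupling partner ⇌ target (K = 3.90 M⁻¹, k = 0.0390 M⁻¹ min⁻¹)
    substrate + coupling partner ⇌ isomer of the product A (K = 0.730 M⁻¹, k = 4.50 × 10⁻⁴ M⁻¹ min⁻¹)
    target ⇌ isomer of the product B (K = 0.390, k = 0.150 min⁻¹)
    crystals ⇌ target, rate k4*(cs4 - [target]) while solid is left; crystals form when [target] > cs4 (solubility = 1.20 M, k = 15.0 min⁻¹)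
    substrate + target → side product (k = 0.0430 M⁻¹ min⁻¹)

The neighbour flask, charged with 0.50 M of substrate and otherwise unchanged, has 5.50 of spare partner, so the wear constant gives a slope of 0.153 h⁻¹ and 26.1% of target at 12 h, and that flask held 27.4%.

(All runs are calculated from invented constants; scatter was added.)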